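The target is opened at the C6–C7 bond of the cyclohexanone ring (C1, C9, C5, C6, C7, C8). The precursor is a doubly dearomatised acylphloroglucinol: the trione ring (C1–C5, C9) carries on C5 the lavandulyl group and an iodomethyl group (C6), on C1 the protected aroyl group and a CMe2–CH=CH–CHO arm (C8, C7). The key step exploits that C6 and C8 stand 1,3-cis on this nearly flat ring: the C6 radical adds 6-exo to the enal β-carbon C7, which closes the bicyclo[3.3.1]nonane and sets C7 with its side chain equatorial. Olefination of the aldehyde then gives the C7 prenyl group.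

Key step: step 16

Atom labels: C1 aroyl bridgehead, C2 enol carbon, C3 prenylated ring carbon, C4 ring carbonyl, C5 lavandulyl bridgehead, C6 ring CH2, C7 prenylated CH, C8 CMe2, C9 bridging carbonyl; O2, O4 and O9 are the oxygens on C2, C4 and C9.

Remark: C5 is created in step 11 without a control element, so both C5 epimers are carried to step 15, where the epimer with C6 cis to the C8 arm is separated and the other is discarded; the enol of the target is written as the C2-hydroxy tautomer.

Step 1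
Reactants: 1 (S)-4-benzyl-1,3-oxazolidin-2-one; 2 3-methylbut-2-enoyl chloride
Product: 4 (S)-4-benzyl-3-(3-methylbut-2-enoyl)-1,3-oxazolidin-2-one, via N-lithio oxazolidinone 3 (not isolated)
Conditions: n-BuLi, THF, −78 °C; then 2, −78 to 0 °C
Reagents that add atoms: none
Why: N-acylation of the lithiated oxazolidinone by the acid chloride attaches the auxiliary for the Evans alkylation; no new stereocenter.

Step 2
Reactants: 4 (S)-4-benzyl-3-(3-methylbut-2-enoyl)-1,3-oxazolidin-2-one; 5 1-bromo-3-methylbut-2-ene (prenyl bromide)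
Product: 7 (S)-4-benzyl-3-[(2S)-5-methyl-2-(prop-1-en-2-yl)hex-4-enoyl]-1,3-oxazolidin-2-one, via sodium dienolate 6 (not isolated)
Conditions: NaN(SiMe3)2, THF, −78 °C; then 5, −78 to −30 °C
Reagents that add atoms: none
Why: Evans alkylation in its deconjugative form: γ-deprotonation gives the chelated Z-dienolate, which is alkylated at Cα on the face away from the benzyl group, so the lavandulyl stereocenter is set and the double bond moves to the isopropenyl position.

Step 3
Reactants: 7 (S)-4-benzyl-3-[(2S)-5-methyl-2-(prop-1-en-2-yl)hex-4-enoyl]-1,3-oxazolidin-2-one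
Product: 8 (S)-lavandulol, (2S)-5-methyl-2-(prop-1-en-2-yl)hex-4-en-1-ol
Conditions: LiBH4, Et2O, H2O (1 equiv), 0 °C
Reagents that add atoms: none
Why: Reductive cleavage of the imide by LiBH4 should give the primary alcohol without touching the α-stereocenter and return the auxiliary.

Step 4
Reactants: 8 (S)-lavandulol
Product: 9 (S)-lavandulyl iodide, (3S)-3-(iodomethyl)-2,6-dimethylhepta-1,5-diene
Conditions: PPh3, iodine, imidazole, CH2Cl2, 0 °C
Reagents that add atoms: iodine [I][I]
Why: Appel-type iodination takes place at the primary carbon, one atom away from the stereocenter, which is therefore retained.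

Step 5
Reactants: 10 5-methoxybenzene-1,3-diol
Product: 11 1-methoxy-3,5-bis(methoxymethoxy)benzene
Conditions: MOMCl, i-Pr2NEt, CH2Cl2, 0 °C to rt
Reagents that add atoms: chloromethyl methyl ether COCCl
Why: Williamson-type acetal ether formation installs the two MOM groups that direct the later ortho-lithiations and leaves the methyl ether as the future O2 substituent.

Step 6
Reactants: 11 1-methoxy-3,5-bis(methoxymethoxy)benzene; 9 (S)-lavandulyl iodide
Product: 13 5-methoxy-1,3-bis(methoxymethoxy)-2-[(2R)-5-methyl-2-(prop-1-en-2-yl)hex-4-enyl]benzene, via aryllithium 12 (not isolated)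
Conditions: n-BuLi, THF, 0 °C; then CuI (10 mol %), 9, −20 °C to rt
Reagents that add atoms: none
Why: Directed ortho-metalation occurs at the position flanked by both MOM ethers (future C5) and the aryl metal is alkylated by the primary iodide in a copper-assisted SN2 reaction; the stereocenter is untouched and its descriptor changes from S to R only through the priority rules.

Step 7
Reactants: 13 5-methoxy-1,3-bis(methoxymethoxy)-2-[(2R)-5-methyl-2-(prop-1-en-2-yl)hex-4-enyl]benzene; 5 1-bromo-3-methylbut-2-ene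
Product: 15 1-methoxy-3,5-bis(methoxymethoxy)-2-(3-methylbut-2-enyl)-4-[(2R)-5-methyl-2-(prop-1-en-2-yl)hex-4-enyl]benzene, via aryllithium 14 (not isolated)
Conditions: n-BuLi, TMEDA, THF, −20 °C; then 5, −78 °C to rt
Reagents that add atoms: none
Why: A second directed ortho-metalation at one of the two equivalent positions between OMe and OMOM, followed by allylic substitution on prenyl bromide, places the prenyl group on the future C3.

Step 8
Reactants: 16 methyl 3,4-dihydroxybenzoate
Product: 17 methyl 3,4-bis(tert-butyldimethylsilyloxy)benzoate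
Conditions: TBSCl, imidazole, DMF, rt
Reagents that add atoms: tert-butyldimethylsilyl chloride CC(C)(C)[Si](C)(C)Cl
Why: Silylation protects the catechol in a form that survives aryllithium, radical and ylide chemistry and is removed by fluoride at the end.

Step 9
Reactants: 15 1-methoxy-3,5-bis(methoxymethoxy)-2-(3-methylbut-2-enyl)-4-[(2R)-5-methyl-2-(prop-1-en-2-yl)hex-4-enyl]benzene; 17 methyl 3,4-bis(tert-butyldimethylsilyloxy)benzoate
Product: 19 [3,4-bis(tert-butyldimethylsilyloxy)phenyl]{6-methoxy-2,4-bis(methoxymethoxy)-5-(3-methylbut-2-enyl)-3-[(2R)-5-methyl-2-(prop-1-en-2-yl)hex-4-enyl]phenyl}methanone, via aryllithium 18 (not isolated)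
Conditions: n-BuLi, TMEDA, THF, −20 °C; then 17, −78 to 0 °C
Reagents that add atoms: none
Why: The last ring CH (between OMe and OMOM, future C1) is lithiated and the aryllithium undergoes acyl substitution on the ester; the di-ortho-substituted ketone formed is too hindered for a second addition.

Step 10
Reactants: 19 [3,4-bis(tert-butyldimethylsilyloxy)phenyl]{6-methoxy-2,4-bis(methoxymethoxy)-5-(3-methylbut-2-enyl)-3-[(2R)-5-methyl-2-(prop-1-en-2-yl)hex-4-enyl]phenyl}methanone
Product: 20 [3,4-bis(tert-butyldimethylsilyloxy)phenyl]{2,4-dihydroxy-6-methoxy-5-(3-methylbut-2-enyl)-3-[(2R)-5-methyl-2-(prop-1-en-2-yl)hex-4-enyl]phenyl}methanone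
Conditions: ZnBr2, n-PrSH, CH2Cl2, 0 °C
Reagents that add atoms: none
Why: Lewis acid and thiol cleave the MOM acetals quickly under non-protic conditions that should spare the aryl silyl ethers and the prenyl-type alkenes, freeing O4 and O9 while O2 stays methylated.

Step 11
Reactants: 20 [3,4-bis(tert-butyldimethylsilyloxy)phenyl]{2,4-dihydroxy-6-methoxy-5-(3-methylbut-2-enyl)-3-[(2R)-5-methyl-2-(prop-1-en-2-yl)hex-4-enyl]phenyl}methanone
Product: 21 4-[3,4-bis(tert-butyldimethylsilyloxy)benzoyl]-5-hydroxy-6-(iodomethyl)-3-methoxy-2-(3-methylbut-2-enyl)-6-[(2R)-5-methyl-2-(prop-1-en-2-yl)hex-4-enyl]cyclohexa-2,4-dien-1-one (both epimers at ring C6, label C5)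
Conditions: LiN(SiMe3)2 (2.2 equiv), THF/toluene, −78 to 0 °C; then CH2I2 (excess), 0 °C to rt
Reagents that add atoms: diiodomethane [I]C[I]
Why: Alkylative dearomatisation: the dianion should react with diiodomethane at C5, the carbon flanked by both oxyanions and so the 1,3-dicarbonyl-like position, to give a neopentyl-type iodide that resists further substitution; there is no facial bias, so both C5 epimers are expected.

Step 12
Reactants: 22 methyl 2,2-dimethoxyacetate; 23 (2-methylprop-1-enyl)magnesium bromide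
Product: 24 1,1-dimethoxy-4-methylpent-3-en-2-one
Conditions: THF, −78 °C; aqueous NH4Cl
Reagents that add atoms: none
Why: Grignard acyl substitution on an α,α-dialkoxy ester stops at the ketone because the chelated tetrahedral adduct survives until work-up.

Step 13
Reactants: 24 1,1-dimethoxy-4-methylpent-3-en-2-one
Product: 25 (2R)-1,1-dimethoxy-4-methylpent-3-en-2-ol
Conditions: RuCl[(S,S)-TsDPEN](p-cymene) (1 mol %), HCO2H/Et3N, rt
Reagents that add atoms: none
Why: Noyori–Ikariya asymmetric transfer hydrogenation reduces the carbonyl group; with the alkenyl group in the role of the π-substituent the (S,S)-catalyst is expected to give the (R)-carbinol.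

Step 14
Reactants: 21 dearomatised iodide (both C5 epimers); 25 (2R)-1,1-dimethoxy-4-methylpent-3-en-2-ol
Product: 27 (6S)-6-[3,4-bis(tert-butyldimethylsilyloxy)benzoyl]-6-[(3E)-5,5-dimethoxy-2-methylpent-3-en-2-yl]-2-(iodomethyl)-5-methoxy-4-(3-methylbut-2-enyl)-2-[(2R)-5-methyl-2-(prop-1-en-2-yl)hex-4-enyl]cyclohex-4-ene-1,3-dione (both epimers at ring C2, label C5), via allyl vinyl ether 26 (not isolated)
Conditions: PPh3, DIAD, toluene, 0 °C to rt; then 80 °C
Reagents that add atoms: none
Why: Mitsunobu O-alkylation of the chelated C9 enol with inversion gives the (S)-configured allyl vinyl ether, whose Claisen rearrangement through a chair transition state with the dimethoxymethyl group equatorial forms the C1–C8 bond on the ring face that makes C1 (S), so the carbinol chirality is transferred to C1 and an E-alkene remains.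

Step 15
Reactants: 27 Claisen product (both C5 epimers)
Product: 28 (2R,6S)-6-[3,4-bis(tert-butyldimethylsilyloxy)benzoyl]-2-(iodomethyl)-5-methoxy-4-(3-methylbut-2-enyl)-6-[(3E)-2-methyl-5-oxopent-3-en-2-yl]-2-[(2R)-5-methyl-2-(prop-1-en-2-yl)hex-4-enyl]cyclohex-4-ene-1,3-dione (iodomethyl cis to the C8 arm)
Conditions: oxalic acid (cat.), THF/H2O, rt; chromatography
Reagents that add atoms: water O
Why: Mild acid hydrolysis of the allylic dimethyl acetal unmasks the E-enal, and the two C5 epimers, now diastereomers at two ring stereocenters, should be separable so that the cis isomer is carried on.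

Step 16
Reactants: 28 cis-configured iodo enal
Product: 29 (1S,5R,7R)-1-[3,4-bis(tert-butyldimethylsilyloxy)benzoyl]-2-methoxy-8,8-dimethyl-3-(3-methylbut-2-enyl)-5-[(2R)-5-methyl-2-(prop-1-en-2-yl)hex-4-enyl]-7-(2-oxoethyl)bicyclo[3.3.1]non-2-ene-4,9-dione
Conditions: Bu3SnH (slow addition), Et3B, air, toluene, 0 °C
Reagents that add atoms: none
Why: The tributyltin radical abstracts iodine from the neopentyl-type iodide, the primary C6 radical adds in a 6-exo-trig Giese fashion to C7, the β-carbon of the enal, and the α-formyl radical formed takes hydrogen from Bu3SnH. The closest known reaction type is the tin hydride mediated conjugate radical cyclisation of alkyl iodides onto enals and enoates. The ring closed is the cyclohexanone ring C1–C9–C5–C6–C7–C8 (6-exo-trig), which completes the bicyclo[3.3.1]nonane. The new stereocenter C7 is set by the chair-like transition state, in which the arm that becomes CH2CHO stays equatorial because the axial position points at C3 of the trione ring; C1 and C5 are already fixed and only their cis arrangement can close. The step needs ring closure to outrun 1,2-acyl migration of the β-keto radical (Dowd–Beckwith-type ring expansion) and attack on the lavandulyl alkenes; the electron-poor, polarity-matched acceptor, the 1,3-cis proximity of C6 and C8 and the low temperature should secure this.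

Step 17
Reactants: 29 bicyclic aldehyde
Product: 30 (1S,5R,7S)-1-[3,4-bis(tert-butyldimethylsilyloxy)benzoyl]-2-methoxy-8,8-dimethyl-3,7-bis(3-methylbut-2-enyl)-5-[(2R)-5-methyl-2-(prop-1-en-2-yl)hex-4-enyl]bicyclo[3.3.1]non-2-ene-4,9-dione
Conditions: isopropyltriphenylphosphonium iodide, n-BuLi, THF, 0 °C; then 29, −78 to 0 °C
Reagents that add atoms: isopropyltriphenylphosphonium iodide CC(C)[P+](c1ccccc1)(c1ccccc1)c1ccccc1.[I-]
Why: Wittig olefination with the non-stabilised isopropylidene ylide should take the aldehyde in preference to the hindered or vinylogous ketones and completes the C7 prenyl group; C7 is untouched and its descriptor changes from R to S only through the priority rules.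

Step 18
Reactants: 30 methyl enol ether
Product: 31 (1S,5R,7S)-1-[3,4-bis(tert-butyldimethylsilyloxy)benzoyl]-2-hydroxy-8,8-dimethyl-3,7-bis(3-methylbut-2-enyl)-5-[(2R)-5-methyl-2-(prop-1-en-2-yl)hex-4-enyl]bicyclo[3.3.1]non-2-ene-4,9-dione
Conditions: LiCl, DMSO, 120 °C
Reagents that add atoms: none
Why: Krapcho-type SN2 attack of chloride on the methyl group of the vinylogous ester frees the enol under neutral conditions that the prenyl-type alkenes tolerate; any silyl ether lost here converges in step 19.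

Step 19
Reactants: 31 bis-silyl ether
Product: 32 (1S,5R,7S)-1-(3,4-dihydroxybenzoyl)-2-hydroxy-8,8-dimethyl-3,7-bis(3-methylbut-2-enyl)-5-[(2R)-5-methyl-2-(prop-1-en-2-yl)hex-4-enyl]bicyclo[3.3.1]non-2-ene-4,9-dione
Conditions: Et3N·3HF, THF, rt, argon
Reagents that add atoms: none
Why: Buffered fluoride cleaves the two aryl silyl ethers without the acid that would cyclise the enol onto a prenyl group; no stereocenter is involved.

Compound list
1 | (S)-4-benzyl-1,3-oxazolidin-2-one | O=C1OC[C@H](Cc2ccccc2)N1 | starting material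
2 | 3-methylbut-2-enoyl chloride | CC(C)=CC(Cl)=O | starting material
3 | N-lithio derivative of 1 | O=C1OC[C@H](Cc2ccccc2)N1[Li] | intermediate
4 | (S)-4-benzyl-3-(3-methylbut-2-enoyl)-1,3-oxazolidin-2-one | O=C1OC[C@H](Cc2ccccc2)N1C(=O)C=C(C)C | intermediate
5 | 1-bromo-3-methylbut-2-ene (prenyl bromide) | CC(C)=CCBr | starting material
6 | sodium Z-dienolate of 4 | O=C1OC[C@H](Cc2ccccc2)N1/C(O[Na])=C/C(C)=C | intermediate
7 | (S)-4-benzyl-3-[(2S)-5-methyl-2-(prop-1-en-2-yl)hex-4-enoyl]-1,3-oxazolidin-2-one | O=C1OC[C@H](Cc2ccccc2)N1C(=O)[C@@H](CC=C(C)C)C(C)=C | intermediate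
8 | (S)-lavandulol, (2S)-5-methyl-2-(prop-1-en-2-yl)hex-4-en-1-ol | OC[C@H](C(C)=C)CC=C(C)C | intermediate
9 | (S)-lavandulyl iodide, (3S)-3-(iodomethyl)-2,6-dimethylhepta-1,5-diene | [I]C[C@H](C(C)=C)CC=C(C)C | intermediate
10 | 5-methoxybenzene-1,3-diol | COc1cc(O)cc(O)c1 | starting material
11 | 1-methoxy-3,5-bis(methoxymethoxy)benzene | COc1cc(OCOC)cc(OCOC)c1 | intermediate
12 | 4-methoxy-2,6-bis(methoxymethoxy)phenyllithium | COc1cc(OCOC)c([Li])c(OCOC)c1 | intermediate
13 | 5-methoxy-1,3-bis(methoxymethoxy)-2-[(2R)-5-methyl-2-(prop-1-en-2-yl)hex-4-enyl]benzene | COc1cc(OCOC)c(C[C@H](C(C)=C)CC=C(C)C)c(OCOC)c1 | intermediate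
14 | aryllithium from 13 (lithium between OMe and OMOM) | COc1c([Li])c(OCOC)c(C[C@H](C(C)=C)CC=C(C)C)c(OCOC)c1 | intermediate
15 | 1-methoxy-3,5-bis(methoxymethoxy)-2-(3-methylbut-2-enyl)-4-[(2R)-5-methyl-2-(prop-1-en-2-yl)hex-4-enyl]benzene | COc1c(CC=C(C)C)c(OCOC)c(C[C@H](C(C)=C)CC=C(C)C)c(OCOC)c1 | intermediate
16 | methyl 3,4-dihydroxybenzoate | COC(=O)c1ccc(O)c(O)c1 | starting material
17 | methyl 3,4-bis(tert-butyldimethylsilyloxy)benzoate | COC(=O)c1ccc(O[Si](C)(C)C(C)(C)C)c(O[Si](C)(C)C(C)(C)C)c1 | intermediate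
18 | aryllithium from 15 (lithium at the last ring position) | COc1c(CC=C(C)C)c(OCOC)c(C[C@H](C(C)=C)CC=C(C)C)c(OCOC)c1[Li] | intermediate
19 | [3,4-bis(tert-butyldimethylsilyloxy)phenyl]{6-methoxy-2,4-bis(methoxymethoxy)-5-(3-methylbut-2-enyl)-3-[(2R)-5-methyl-2-(prop-1-en-2-yl)hex-4-enyl]phenyl}methanone | COc1c(CC=C(C)C)c(OCOC)c(C[C@H](C(C)=C)CC=C(C)C)c(OCOC)c1C(=O)c1ccc(O[Si](C)(C)C(C)(C)C)c(O[Si](C)(C)C(C)(C)C)c1 | intermediate
20 | [3,4-bis(tert-butyldimethylsilyloxy)phenyl]{2,4-dihydroxy-6-methoxy-5-(3-methylbut-2-enyl)-3-[(2R)-5-methyl-2-(prop-1-en-2-yl)hex-4-enyl]phenyl}methanone | COc1c(CC=C(C)C)c(O)c(C[C@H](C(C)=C)CC=C(C)C)c(O)c1C(=O)c1ccc(O[Si](C)(C)C(C)(C)C)c(O[Si](C)(C)C(C)(C)C)c1 | intermediate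
21 | 4-[3,4-bis(tert-butyldimethylsilyloxy)benzoyl]-5-hydroxy-6-(iodomethyl)-3-methoxy-2-(3-methylbut-2-enyl)-6-[(2R)-5-methyl-2-(prop-1-en-2-yl)hex-4-enyl]cyclohexa-2,4-dien-1-one, both C5 epimers (C5 left open in the SMILES) | COC1=C(CC=C(C)C)C(=O)C(C[I])(C[C@H](C(C)=C)CC=C(C)C)C(O)=C1C(=O)c1ccc(O[Si](C)(C)C(C)(C)C)c(O[Si](C)(C)C(C)(C)C)c1 | intermediate
22 | methyl 2,2-dimethoxyacetate | COC(OC)C(=O)OC | starting material
23 | (2-methylprop-1-enyl)magnesium bromide | CC(C)=C[Mg]Br | starting material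
24 | 1,1-dimethoxy-4-methylpent-3-en-2-one | COC(OC)C(=O)C=C(C)C | intermediate
25 | (2R)-1,1-dimethoxy-4-methylpent-3-en-2-ol | COC(OC)[C@H](O)C=C(C)C | intermediate
26 | 4-[3,4-bis(tert-butyldimethylsilyloxy)benzoyl]-5-{[(2S)-1,1-dimethoxy-4-methylpent-3-en-2-yl]oxy}-6-(iodomethyl)-3-methoxy-2-(3-methylbut-2-enyl)-6-[(2R)-5-methyl-2-(prop-1-en-2-yl)hex-4-enyl]cyclohexa-2,4-dien-1-one, both C5 epimers | COC1=C(CC=C(C)C)C(=O)C(C[I])(C[C@H](C(C)=C)CC=C(C)C)C(O[C@H](C(OC)OC)C=C(C)C)=C1C(=O)c1ccc(O[Si](C)(C)C(C)(C)C)c(O[Si](C)(C)C(C)(C)C)c1 | intermediate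
27 | (6S)-6-[3,4-bis(tert-butyldimethylsilyloxy)benzoyl]-6-[(3E)-5,5-dimethoxy-2-methylpent-3-en-2-yl]-2-(iodomethyl)-5-methoxy-4-(3-methylbut-2-enyl)-2-[(2R)-5-methyl-2-(prop-1-en-2-yl)hex-4-enyl]cyclohex-4-ene-1,3-dione, both C5 epimers (C5 left open in the SMILES) | C=C(C)[C@H](CC=C(C)C)CC1(C[I])C(=O)[C@@](C(=O)c2ccc(O[Si](C)(C)C(C)(C)C)c(O[Si](C)(C)C(C)(C)C)c2)(C(C)(C)/C=C/C(OC)OC)C(OC)=C(CC=C(C)C)C1=O | intermediate
28 | (2R,6S)-6-[3,4-bis(tert-butyldimethylsilyloxy)benzoyl]-2-(iodomethyl)-5-methoxy-4-(3-methylbut-2-enyl)-6-[(3E)-2-methyl-5-oxopent-3-en-2-yl]-2-[(2R)-5-methyl-2-(prop-1-en-2-yl)hex-4-enyl]cyclohex-4-ene-1,3-dione | C=C(C)[C@H](CC=C(C)C)C[C@]1(C[I])C(=O)[C@@](C(=O)c2ccc(O[Si](C)(C)C(C)(C)C)c(O[Si](C)(C)C(C)(C)C)c2)(C(C)(C)/C=C/C=O)C(OC)=C(CC=C(C)C)C1=O | intermediate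
29 | (1S,5R,7R)-1-[3,4-bis(tert-butyldimethylsilyloxy)benzoyl]-2-methoxy-8,8-dimethyl-3-(3-methylbut-2-enyl)-5-[(2R)-5-methyl-2-(prop-1-en-2-yl)hex-4-enyl]-7-(2-oxoethyl)bicyclo[3.3.1]non-2-ene-4,9-dione | C=C(C)[C@H](CC=C(C)C)C[C@]12C[C@H](CC=O)C(C)(C)[C@](C(=O)c3ccc(O[Si](C)(C)C(C)(C)C)c(O[Si](C)(C)C(C)(C)C)c3)(C1=O)C(OC)=C(CC=C(C)C)C2=O | intermediate
30 | (1S,5R,7S)-1-[3,4-bis(tert-butyldimethylsilyloxy)benzoyl]-2-methoxy-8,8-dimethyl-3,7-bis(3-methylbut-2-enyl)-5-[(2R)-5-methyl-2-(prop-1-en-2-yl)hex-4-enyl]bicyclo[3.3.1]non-2-ene-4,9-dione | C=C(C)[C@H](CC=C(C)C)C[C@]12C[C@H](CC=C(C)C)C(C)(C)[C@](C(=O)c3ccc(O[Si](C)(C)C(C)(C)C)c(O[Si](C)(C)C(C)(C)C)c3)(C1=O)C(OC)=C(CC=C(C)C)C2=O | intermediate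
31 | (1S,5R,7S)-1-[3,4-bis(tert-butyldimethylsilyloxy)benzoyl]-2-hydroxy-8,8-dimethyl-3,7-bis(3-methylbut-2-enyl)-5-[(2R)-5-methyl-2-(prop-1-en-2-yl)hex-4-enyl]bicyclo[3.3.1]non-2-ene-4,9-dione | C=C(C)[C@H](CC=C(C)C)C[C@]12C[C@H](CC=C(C)C)C(C)(C)[C@](C(=O)c3ccc(O[Si](C)(C)C(C)(C)C)c(O[Si](C)(C)C(C)(C)C)c3)(C1=O)C(O)=C(CC=C(C)C)C2=O | intermediate
32 | (1S,5R,7S)-1-(3,4-dihydroxybenzoyl)-2-hydroxy-8,8-dimethyl-3,7-bis(3-methylbut-2-enyl)-5-[(2R)-5-methyl-2-(prop-1-en-2-yl)hex-4-enyl]bicyclo[3.3.1]non-2-ene-4,9-dione | C=C(C)[C@H](CC=C(C)C)C[C@]12C[C@H](CC=C(C)C)C(C)(C)[C@](C(=O)c3ccc(O)c(O)c3)(C1=O)C(O)=C(CC=C(C)C)C2=O | target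

Total step count: 19
Longest linear sequence: 15 steps (steps 1–4, 6, 7, 9–11, 14–19)

Steps most likely to fail

1. Step 16. The primary radical at C6 may be lost before it reaches C7: by 1,2-acyl migration through the C4 or C9 carbonyl (ring expansion), by addition to the isopropenyl or prenyl alkene of the lavandulyl chain, or by early hydrogen transfer; the stannane may also reduce the enal. Fallback: the order of the last two carbon–carbon bond formations is reversed and the acceptor is changed from an enal to a conjugated diene. Setting out from 28, olefination with isopropylidenetriphenylphosphorane (as in step 17) should give the dienyl iodide F1. Radical generation from F1 (Bu3SnH, Et3B, air, low temperature) then closes the ring by 6-exo addition to the diene terminus C7; the allyl radical formed should take hydrogen at its less substituted end. The route is rejoined at 30, and no aldehyde is exposed to tin hydride or to the later ylide. This does not remove the risk of 1,2-acyl migration, which both variants share.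

2. Step 14. The Mitsunobu reaction may alkylate the wrong oxygen (aroyl oxygen or O4), the hindered allylic alcohol may ionise or react at its far terminus with loss of optical purity, and the rearrangement may pass through a boat or go on by a Cope shift to C3. Fallback: the carbon–oxygen bond is formed at the ring carbon instead of at the carbinol carbon. Setting out from 21, oxalyl chloride and catalytic DMF should give the vinylogous acid chloride F2, in which chlorine marks C9. The (S)-alcohol F3 (from 24 with the enantiomeric ruthenium catalyst of step 13) then displaces chloride by addition–elimination (i-Pr2NEt, DMAP, CH2Cl2) with retention at the carbinol carbon. This comes back to the route at 26, which is heated to 27 as in step 14.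

3. Step 11. Diiodomethane may react too slowly, the dianion may be alkylated on oxygen, or attack may occur at C3 instead of C5. Fallback: C6 is introduced at the alcohol oxidation level by a reversible, carbon-selective aldol reaction. Setting out from 20, aqueous formaldehyde with NaHCO3 in THF should give the hydroxymethyl dienone F4. Appel iodination (PPh3, iodine, imidazole) then comes back to the route at 21.

Further compounds
F1 | step 16 | (2R,6S)-6-[3,4-bis(tert-butyldimethylsilyloxy)benzoyl]-6-[(3E)-2,6-dimethylhepta-3,5-dien-2-yl]-2-(iodomethyl)-5-methoxy-4-(3-methylbut-2-enyl)-2-[(2R)-5-methyl-2-(prop-1-en-2-yl)hex-4-enyl]cyclohex-4-ene-1,3-dione | C=C(C)[C@H](CC=C(C)C)C[C@]1(C[I])C(=O)[C@@](C(=O)c2ccc(O[Si](C)(C)C(C)(C)C)c(O[Si](C)(C)C(C)(C)C)c2)(C(C)(C)/C=C/C=C(C)C)C(OC)=C(CC=C(C)C)C1=O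
F2 | step 14 | 4-[3,4-bis(tert-butyldimethylsilyloxy)benzoyl]-5-chloro-6-(iodomethyl)-3-methoxy-2-(3-methylbut-2-enyl)-6-[(2R)-5-methyl-2-(prop-1-en-2-yl)hex-4-enyl]cyclohexa-2,4-dien-1-one, both C5 epimers | COC1=C(CC=C(C)C)C(=O)C(C[I])(C[C@H](C(C)=C)CC=C(C)C)C(Cl)=C1C(=O)c1ccc(O[Si](C)(C)C(C)(C)C)c(O[Si](C)(C)C(C)(C)C)c1
F3 | step 14 | (2S)-1,1-dimethoxy-4-methylpent-3-en-2-ol | COC(OC)[C@@H](O)C=C(C)C
F4 | step 11 | 4-[3,4-bis(tert-butyldimethylsilyloxy)benzoyl]-5-hydroxy-6-(hydroxymethyl)-3-methoxy-2-(3-methylbut-2-enyl)-6-[(2R)-5-methyl-2-(prop-1-en-2-yl)hex-4-enyl]cyclohexa-2,4-dien-1-one, both C5 epimers | COC1=C(CC=C(C)C)C(=O)C(CO)(C[C@H](C(C)=C)CC=C(C)C)C(O)=C1C(=O)c1ccc(O[Si](C)(C)C(C)(C)C)c(O[Si](C)(C)C(C)(C)C)c1
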